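The synthesis rests on opening ring C at C3–C4: that bond is formed as a C3=C4 alkene by ring-closing olefin metathesis between a vinyl group on C4a of ring A and the terminal vinyl group of an allyl ether whose carbinol carbon is the future C2 and already bears ring B. In a single operation the metathesis closes the pyran ring and completes the flavonoid skeleton without touching C2, which is set beforehand by iridium-catalysed asymmetric allylic etherification. The precursor is a hexasubstituted benzene carrying three adjacent methoxy groups, a vinyl group, the (S)-1-[4-(methoxymethoxy)phenyl]allyloxy group and a prenyl group. Wacker oxidation at C4, O5 demethylation and acetal cleavage then give the flavanone.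

Key step: step 10

Remark on numbering: flavanone numbering is used (ring A = oxygenated benzo ring C4a–C8a, ring B = the 4-oxygenated phenyl ring on C2, ring C = pyran ring O1–C4); fragment 1 is the ring A phenol 9, fragment 2 the cinnamyl carbonate 13; MOM = methoxymethyl.

Assumption: L is O,O′-[(S)-1,1′-binaphthalene-2,2′-diyl] N,N-bis[(S)-1-phenylethyl]phosphoramidite, and its (Sa,Sc,Sc) hand is taken to be the one that gives (S)-1-arylallyl aryl ethers; if the sense of induction were the opposite, the (Ra,Rc,Rc) ligand would be used with no other change.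

Step 1
Reactants: 1 3,4,5-trimethoxyphenol
Product: 2 1,2,3-trimethoxy-5-(methoxymethoxy)benzene
Conditions: MOMCl, i-Pr2NEt, CH2Cl2, 0 °C → rt
Reagents that add atoms: chloromethyl methyl ether (MOMCl), COCCl
Why: O-alkylation of the phenol by the reactive α-chloro ether (acetal formation) installs a group that protects the oxygen and later directs ortho-metalation.

Step 2
Reactants: 2 1,2,3-trimethoxy-5-(methoxymethoxy)benzene; 3 prenyl bromide (1-bromo-3-methylbut-2-ene)
Product: 5 1,2,3-trimethoxy-5-(methoxymethoxy)-4-(3-methylbut-2-enyl)benzene, via aryllithium 4 (not isolated)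
Conditions: n-BuLi, TMEDA, THF, 0 °C; then CuBr·SMe2 (10 mol%), 3, −78 °C → rt
Reagents that add atoms: none
Why: Directed ortho-metalation places lithium on the carbon flanked by the OMOM and a methoxy group (the two such sites are equivalent), and copper-catalysed SN2 allylation of the aryllithium by the primary allylic bromide should give the linear prenyl arene.

Step 3
Reactants: 5 1,2,3-trimethoxy-5-(methoxymethoxy)-4-(3-methylbut-2-enyl)benzene
Product: 6 3,4,5-trimethoxy-2-(3-methylbut-2-enyl)phenol
Conditions: HCl (0.5 M in MeOH), rt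
Reagents that add atoms: none
Why: Acid-catalysed acetal exchange with methanol cleaves the aryl MOM ether far faster than the trisubstituted olefin is protonated, so the prenyl group should survive at room temperature.

Step 4
Reactants: 6 3,4,5-trimethoxy-2-(3-methylbut-2-enyl)phenol
Product: 8 2-hydroxy-4,5,6-trimethoxy-3-(3-methylbut-2-enyl)benzaldehyde, via salicyl alcohol 7 (not isolated)
Conditions: MgCl2, Et3N, (CH2O)n, MeCN, reflux; aq. HCl work-up
Reagents that add atoms: formaldehyde (from paraformaldehyde), C=O
Why: Magnesium-mediated ortho-formylation (Casnati–Skattebøl): the magnesium phenoxide delivers formaldehyde to the only free ortho carbon, and the benzylic alkoxide so formed is oxidised to the aldehyde by hydride transfer to a second formaldehyde.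

Step 5
Reactants: 8 2-hydroxy-4,5,6-trimethoxy-3-(3-methylbut-2-enyl)benzaldehyde
Product: 9 3,4,5-trimethoxy-2-(3-methylbut-2-enyl)-6-vinylphenol
Conditions: Ph3PCH3Br (2.5 equiv), KOt-Bu (3.5 equiv), THF, 0 °C → rt
Reagents that add atoms: methyltriphenylphosphonium bromide, C[P+](c1ccccc1)(c1ccccc1)c1ccccc1.[Br-]
Why: Wittig methylenation with excess non-stabilised ylide, the extra base holding the phenol as its phenoxide, converts the salicylaldehyde into the ortho-vinylphenol, which is used without storage.

Step 6
Reactants: 10 methyl (E)-4-hydroxycinnamate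
Product: 11 methyl (E)-3-[4-(methoxymethoxy)phenyl]prop-2-enoate
Conditions: MOMCl, i-Pr2NEt, CH2Cl2, 0 °C → rt
Reagents that add atoms: chloromethyl methyl ether (MOMCl), COCCl
Why: O-alkylation of the phenol as in step 1 masks the future 4′-hydroxyl with a group stable to hydride, base, ruthenium and palladium.

Step 7
Reactants: 11 methyl (E)-3-[4-(methoxymethoxy)phenyl]prop-2-enoate
Product: 12 (E)-3-[4-(methoxymethoxy)phenyl]prop-2-en-1-ol
Conditions: i-Bu2AlH (2.5 equiv), CH2Cl2, −78 °C; aq. KNaC4H4O6 (potassium sodium tartrate) work-up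
Reagents that add atoms: none
Why: 1,2-Reduction of the conjugated ester by the aluminium hydride at low temperature gives the allylic alcohol without touching the E olefin or the acetal.

Step 8
Reactants: 12 (E)-3-[4-(methoxymethoxy)phenyl]prop-2-en-1-ol
Product: 13 (E)-3-[4-(methoxymethoxy)phenyl]prop-2-enyl methyl carbonate
Conditions: ClCO2Me, pyridine, CH2Cl2, 0 °C
Reagents that add atoms: methyl chloroformate, COC(=O)Cl
Why: Acylation of the primary allylic alcohol by the chloroformate gives the carbonate leaving group needed for ionisation by iridium.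

Step 9
Reactants: 9 3,4,5-trimethoxy-2-(3-methylbut-2-enyl)-6-vinylphenol; 13 (E)-3-[4-(methoxymethoxy)phenyl]prop-2-enyl methyl carbonate
Product: 15 (S)-1-[4-(methoxymethoxy)phenyl]prop-2-enyl 3,4,5-trimethoxy-2-(3-methylbut-2-enyl)-6-vinylphenyl ether, via lithium phenoxide 14 (not isolated)
Conditions: LiN(SiMe3)2 (1.0 equiv), THF, 0 °C; then 13 (1.3 equiv), [Ir(cod)Cl]2 (2 mol%), (Sa,Sc,Sc)-L (4 mol%, pre-activated with n-PrNH2), THF, rt → 40 °C
Reagents that add atoms: none
Why: Iridium-catalysed asymmetric allylic etherification: the cyclometalated monovalent-iridium phosphoramidite complex ionises the carbonate to an allyl-iridium species that the phenoxide attacks at the aryl-bearing terminus, the chiral ligand fixing the face of attack and thereby the (S) configuration of the future C2.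

Step 10
Reactants: 15 (S)-1-[4-(methoxymethoxy)phenyl]prop-2-enyl 3,4,5-trimethoxy-2-(3-methylbut-2-enyl)-6-vinylphenyl ether
Product: 16 (2S)-5,6,7-trimethoxy-2-[4-(methoxymethoxy)phenyl]-8-(3-methylbut-2-enyl)-2H-chromene
Conditions: second-generation Grubbs catalyst RuCl2(=CHPh)(H2IMes)(PCy3) (5 mol%), CH2Cl2 (0.01 M), 40 °C, argon sparge
Reagents that add atoms: none
Why: The ruthenium benzylidene exchanges onto one of the two terminal vinyl groups, and the new alkylidene adds across the neighbouring vinyl group to a ruthenacyclobutane whose cycloreversion gives the C3=C4 double bond and Ru=CH2, ethylene being swept out to drive the reaction. This is ring-closing olefin metathesis of an ortho-vinylaryl allyl ether, an established entry to 2H-chromenes. Ring C is closed as a six-membered ring with the new alkene endocyclic, the two reacting carbons being held next to each other by the C4a–C8a–O1–C2 tether on ring A. No stereocentre is created; C2 keeps its (S) configuration because metathesis breaks none of its σ-bonds and the medium is neutral and aprotic. The step needs chemoselectivity for the two monosubstituted olefins over the trisubstituted prenyl olefin (which would close a seven-membered benzoxepine with loss of isobutene) and over intermolecular metathesis; this is secured by the much slower engagement of trisubstituted alkenes by ruthenium, by the kinetic preference for six- over seven-membered closure, and by high dilution.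

Step 11
Reactants: 16 (2S)-5,6,7-trimethoxy-2-[4-(methoxymethoxy)phenyl]-8-(3-methylbut-2-enyl)-2H-chromene
Product: 17 (2S)-5,6,7-trimethoxy-2-[4-(methoxymethoxy)phenyl]-8-(3-methylbut-2-enyl)chroman-4-one
Conditions: PdCl2 (10 mol%), CuCl (20 mol%), O2 (1 atm), DMF–H2O (7:1), 40 °C
Reagents that add atoms: water, O
Why: Tsuji–Wacker oxidation: water should attack the palladium-bound C3=C4 olefin at C4, where positive charge is stabilised by the oxygenated ring A and is not opposed by the electron-withdrawing C2–O1 bond, and β-hydride elimination with tautomerisation gives the C4 ketone, while the trisubstituted prenyl olefin is not oxidised at a competitive rate by divalent palladium.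

Step 12
Reactants: 17 (2S)-5,6,7-trimethoxy-2-[4-(methoxymethoxy)phenyl]-8-(3-methylbut-2-enyl)chroman-4-one
Product: 18 (2S)-5-hydroxy-6,7-dimethoxy-2-[4-(methoxymethoxy)phenyl]-8-(3-methylbut-2-enyl)chroman-4-one
Conditions: MgI2·OEt2 (3 equiv), toluene–Et2O, 60 °C; water work-up
Reagents that add atoms: none
Why: Chelation-controlled ether cleavage: magnesium bridges the C4 carbonyl and the peri O5 methoxy oxygen and iodide removes that methyl group by SN2, so the unchelated O6 and O7 methyl ethers, the prenyl olefin and C2 should stay as they are.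

Step 13
Reactants: 18 (2S)-5-hydroxy-6,7-dimethoxy-2-[4-(methoxymethoxy)phenyl]-8-(3-methylbut-2-enyl)chroman-4-one
Product: 19 (2S)-5-hydroxy-2-(4-hydroxyphenyl)-6,7-dimethoxy-8-(3-methylbut-2-enyl)chroman-4-one
Conditions: aq. HCl (3 M), MeOH, 40 °C
Reagents that add atoms: none
Why: Acid-catalysed acetal methanolysis frees the 4′-phenol under conditions too mild to protonate the prenyl olefin appreciably or to open the hydrogen-bonded 5-hydroxyflavanone, so C2 should remain (S).

Compound list
1 | 3,4,5-trimethoxyphenol | COc1cc(O)cc(OC)c1OC | starting material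
2 | 1,2,3-trimethoxy-5-(methoxymethoxy)benzene | COCOc1cc(OC)c(OC)c(OC)c1 | intermediate
3 | prenyl bromide (1-bromo-3-methylbut-2-ene) | CC(C)=CCBr | starting material
4 | [6-(methoxymethoxy)-2,3,4-trimethoxyphenyl]lithium | [Li]c1c(OCOC)cc(OC)c(OC)c1OC | intermediate
5 | 1,2,3-trimethoxy-5-(methoxymethoxy)-4-(3-methylbut-2-enyl)benzene | COCOc1cc(OC)c(OC)c(OC)c1CC=C(C)C | intermediate
6 | 3,4,5-trimethoxy-2-(3-methylbut-2-enyl)phenol | COc1cc(O)c(CC=C(C)C)c(OC)c1OC | intermediate
7 | 2-(hydroxymethyl)-3,4,5-trimethoxy-6-(3-methylbut-2-enyl)phenol (present as its magnesium salt) | COc1c(OC)c(OC)c(CO)c(O)c1CC=C(C)C | intermediate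
8 | 2-hydroxy-4,5,6-trimethoxy-3-(3-methylbut-2-enyl)benzaldehyde | COc1c(OC)c(OC)c(C=O)c(O)c1CC=C(C)C | intermediate
9 | 3,4,5-trimethoxy-2-(3-methylbut-2-enyl)-6-vinylphenol | COc1c(OC)c(OC)c(C=C)c(O)c1CC=C(C)C | intermediate
10 | methyl (E)-4-hydroxycinnamate | COC(=O)/C=C/c1ccc(O)cc1 | starting material
11 | methyl (E)-3-[4-(methoxymethoxy)phenyl]prop-2-enoate | COCOc1ccc(/C=C/C(=O)OC)cc1 | intermediate
12 | (E)-3-[4-(methoxymethoxy)phenyl]prop-2-en-1-ol | COCOc1ccc(/C=C/CO)cc1 | intermediate
13 | (E)-3-[4-(methoxymethoxy)phenyl]prop-2-enyl methyl carbonate | COCOc1ccc(/C=C/COC(=O)OC)cc1 | intermediate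
14 | lithium 3,4,5-trimethoxy-2-(3-methylbut-2-enyl)-6-vinylphenoxide | COc1c(OC)c(OC)c(C=C)c([O-])c1CC=C(C)C.[Li+] | intermediate
15 | (S)-1-[4-(methoxymethoxy)phenyl]prop-2-enyl 3,4,5-trimethoxy-2-(3-methylbut-2-enyl)-6-vinylphenyl ether | COc1c(OC)c(C=C)c(O[C@H](c2ccc(OCOC)cc2)C=C)c(CC=C(C)C)c1OC | intermediate
16 | (2S)-5,6,7-trimethoxy-2-[4-(methoxymethoxy)phenyl]-8-(3-methylbut-2-enyl)-2H-chromene | COc1c(OC)c2c(c(CC=C(C)C)c1OC)O[C@H](c1ccc(OCOC)cc1)C=C2 | intermediate
17 | (2S)-5,6,7-trimethoxy-2-[4-(methoxymethoxy)phenyl]-8-(3-methylbut-2-enyl)chroman-4-one | COc1c(OC)c2c(c(CC=C(C)C)c1OC)O[C@H](c1ccc(OCOC)cc1)CC2=O | intermediate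
18 | (2S)-5-hydroxy-6,7-dimethoxy-2-[4-(methoxymethoxy)phenyl]-8-(3-methylbut-2-enyl)chroman-4-one | COc1c(O)c2c(c(CC=C(C)C)c1OC)O[C@H](c1ccc(OCOC)cc1)CC2=O | intermediate
19 | (2S)-5-hydroxy-2-(4-hydroxyphenyl)-6,7-dimethoxy-8-(3-methylbut-2-enyl)chroman-4-one | COc1c(O)c2c(c(CC=C(C)C)c1OC)O[C@H](c1ccc(O)cc1)CC2=O | target

Total step count: 13. Longest linear sequence: 10 steps (steps 1–5, then 9–13); fragment 2 is made in steps 6–8.

Steps most likely to fail

Step 9. The doubly ortho-substituted, electron-rich phenoxide may attack the allyl-iridium intermediate slowly, so that linear ether formation and reversible ionisation of the branched ether erode regio- and enantiopurity. The fallback delivers the oxygen with a small nucleophile first and attaches the hindered phenol afterwards by SN2. Setting out from carbonate 13, iridium-catalysed allylic substitution with KOSiEt3 ([Ir(cod)Cl]2, the (Ra,Rc,Rc) ligand, CH2Cl2) should give triethyl{[(1R)-1-[4-(methoxymethoxy)phenyl]prop-2-enyl]oxy}silane F1. Treatment with n-Bu4NF in THF frees (1R)-1-[4-(methoxymethoxy)phenyl]prop-2-en-1-ol F2. Mitsunobu coupling of F2 with phenol 9 (PPh3, DIAD, toluene, 0 °C) proceeds with inversion and comes back to the route at 15.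

Step 10. The ruthenium alkylidene may engage the prenyl olefin (seven-membered closure), a ruthenium hydride formed by catalyst decay may shift the allyl ether double bond into conjugation and destroy C2, or turnover may stall at the doubly ortho-flanked styrene. The fallback builds ring C without metathesis, by an organocatalytic oxa-Michael/aldol condensation followed by excision of the extra carbon. Setting out from alcohol 12, MnO2 in CH2Cl2 gives (E)-3-[4-(methoxymethoxy)phenyl]prop-2-enal F3. Salicylaldehyde 8 and F3 are combined under a diarylprolinol trimethylsilyl ether with 2-nitrobenzoic acid (iminium catalysis, toluene, rt; the catalyst enantiomer that places ring B as in 16). This should give (2R)-5,6,7-trimethoxy-2-[4-(methoxymethoxy)phenyl]-8-(3-methylbut-2-enyl)-2H-chromene-3-carbaldehyde F4, whose descriptor differs from that of 16 only because the formyl group raises the priority of C3. Tsuji–Wilkinson decarbonylation with RhCl(PPh3)3 (toluene, reflux) comes back to the route at 16.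

Step 11. Hydroxypalladation of the internal, conjugated olefin may be slow, water may add at C3, or β-hydride elimination towards C2 may lead on to over-oxidation to the flavone. The fallback is Markovnikov hydration by hydrogen-atom transfer followed by alcohol oxidation. Setting out from 16, Mn(dpm)3 (cat.), PhSiH3 and O2 in i-PrOH at 0 °C transfer a hydrogen atom to C3. This gives the C4 benzylic radical stabilised by ring A, faster than transfer to the isolated prenyl olefin, and trapping by O2 and reduction should give (2S)-5,6,7-trimethoxy-2-[4-(methoxymethoxy)phenyl]-8-(3-methylbut-2-enyl)chroman-4-ol F5 as both C4 epimers. Dess–Martin periodinane (NaHCO3, CH2Cl2) comes back to the route at 17.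

Further compounds
F1 | step 9 | triethyl{[(1R)-1-[4-(methoxymethoxy)phenyl]prop-2-enyl]oxy}silane | CC[Si](CC)(CC)O[C@@H](c1ccc(OCOC)cc1)C=C
F2 | step 9 | (1R)-1-[4-(methoxymethoxy)phenyl]prop-2-en-1-ol | O[C@@H](c1ccc(OCOC)cc1)C=C
F3 | step 10 | (E)-3-[4-(methoxymethoxy)phenyl]prop-2-enal | COCOc1ccc(/C=C/C=O)cc1
F4 | step 10 | (2R)-5,6,7-trimethoxy-2-[4-(methoxymethoxy)phenyl]-8-(3-methylbut-2-enyl)-2H-chromene-3-carbaldehyde | COc1c(OC)c2c(c(CC=C(C)C)c1OC)O[C@H](c1ccc(OCOC)cc1)C(C=O)=C2
F5 | step 11 | (2S)-5,6,7-trimethoxy-2-[4-(methoxymethoxy)phenyl]-8-(3-methylbut-2-enyl)chroman-4-ol (both C4 epimers) | COc1c(OC)c2c(c(CC=C(C)C)c1OC)O[C@H](c1ccc(OCOC)cc1)CC2O
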